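Ring positions are discussed as O1, C2, C3 (benzyl-bearing), C4 (carbinol-bearing), C5; the carbinol carbon is Cα, ring A is the aryl group of the benzyl substituent and ring B the aryl group on Cα. The systematic names in the compound list use IUPAC locants, in which the carbinol-bearing ring carbon is oxolane C3. TIPS = triisopropylsilyl.

Compound numbers used throughout: 1 oxetan-3-one; 2 triethyl phosphonoacetate; 3 oxetanylidene acetate; 4 oxetanyl acetate; 5 vanillin; 6 O-TIPS-vanillin; 7 aldol adduct; 8 its acetate; 9 (E)-acrylate; 10 (E)-allylic alcohol; 11 benzylidene tetrahydrofuran methanol; 12 trans-benzyl tetrahydrofuran methanol; 13 aldehyde; 14 4-bromo-2-methoxyphenol; 15 its TIPS ether; 16 arylmagnesium bromide; 17 bis-TIPS carbinol; 18 target.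

## Analysis of the target

The target is a tetrahydrofuran whose C2 and C5 are unsubstituted CH2–O groups, whose C3 carries a 4-hydroxy-3-methoxybenzyl group (ring A) and whose C4 carries a secondary benzylic carbinol Cα bearing a second guaiacyl ring (ring B). There are three contiguous stereocentres, C3 (R), C4 (R) and Cα (R). The two ring substituents are trans, and Cα lies outside the ring, so its configuration has to be set by acyclic induction from C4 or by a reagent. The sensitive groups are the two free phenols and above all the para-hydroxybenzylic alcohol, which ionises under acid and is prone to C–O hydrogenolysis. The final deprotection should therefore be neither acidic nor reductive, which is why the phenols are carried as TIPS ethers and released with buffered fluoride. The difficulty is that the ring has no carbonyl or other handle on C2 and C5, so absolute configuration must be brought into a sparsely functionalised ring and then relayed to two further centres. The feature on which the plan rests is that C4 carries two oxygenated carbons, C5 and Cα. With Cα taken back to the CH2OH level, C4 is the C3 of a 3-substituted oxetane whose two CH2–O arms are enantiotopic. An oxygen on C2 that opens one arm forms O1–C5, closes the tetrahydrofuran and makes C4 stereogenic, while the other arm is released as the CH2OH that becomes Cα.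

## Retrosynthetic reasoning

Target 18 is traced back to the bis-silyl ether 17 by cleavage of the two aryl O–Si bonds. Silyl ethers are chosen because their removal with fluoride leaves the benzylic C–OH bond untouched.

Carbinol 17 is cut at the Cα–aryl bond into aldehyde 13 and the arylmagnesium bromide 16, which comes from bromide 15 and thus from bromophenol 14. The cut is made here because it puts Cα at the aldehyde level, directly reachable from a CH2OH group, and because addition of an aryl nucleophile to 13 is the direction in which 1,2-induction from C4 is expected to favour the (R)-carbinol. The forward reaction has to add to an α-branched aldehyde without epimerising C4.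

Aldehyde 13 comes from the primary alcohol 12 by oxidation. C4 is α to the new carbonyl, but the trans arrangement is the more stable one, so base would not drive it to the cis isomer.

Alcohol 12 is traced back to the benzylidene compound 11 by removing the two hydrogens at C3 and the benzylic carbon. Keeping C3 planar up to this point means that its configuration is created only once C4 exists. The forward hydrogenation must deliver hydrogen from the face of the CH2OH group, which places the benzyl group trans.

Alcohol 11 is cut at O1–C5, the key disconnection, which leads to the achiral oxetane 10. It is chosen over any C–C disconnection of the ring because it turns the creation of C4 into a choice between two enantiotopic CH2 groups, which a chiral cobalt–salen Lewis acid can make catalytically. The forward reaction has to open the oxetane with the allylic hydroxyl of 10 without ionising that hydroxyl.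

Allylic alcohol 10 comes from ester 9 by reduction, and 9 is cut at the C3=CH bond into the ester 4 and the aldehyde 6 by way of aldol adduct 7 and its acetate 8. This cut brings ring A and the future benzylic carbon in from protected vanillin and places the oxetane on the α-carbon of a simple acetate.

Ester 4 is the hydrogenation product of alkylidene ester 3, which arises from ketone 1 and phosphonate 2 by olefination. Aldehyde 6 is the silyl ether of vanillin 5.

## Alternatives that were turned down

Alternative 1: The C4–Cα and C3–benzyl bonds are cut in a three-component union on a carbohydrate-derived bicyclic enone, and C2 and C5 are carved out of the template afterwards.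
- Forward key step: the anion of dithiane A4 adds in conjugate fashion to the enone of template A2 from the face opposite the anhydro bridge. The enolate is then trapped by bromide A5 trans to the new substituent, giving A1.
- For: one flask sets both ring stereocentres and their trans relation on a rigid bicycle, needs no chiral catalyst, brings in both aryl groups convergently and already holds Cα as a masked ketone.
- Against: working the configuration of A1 back gives (1R,5S) bridgeheads, that is template A2, whereas cellulose pyrolysis supplies the antipode A3. Addition anti to the bridge of A3 would end at the enantiomer of the target, so the template would have to be made.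
- Against: a long degradative sequence follows the key step. It needs oxygen insertion beside the ketone, reduction, glycol cleavage to remove one template carbon, reductive closure of the tetrahydrofuran and dithiane removal next to two electron-rich arenes. The resulting aryl ketone must then be reduced, and its intrinsic Felkin sense is expected to give the wrong Cα epimer, because hydride takes the place that the aryl group takes in step 11.
- Comparison: this route is stronger on the security of the C3/C4 trans relation and on independence from a chiral catalyst. The chosen route offers instead a catalytic entry from achiral materials in which either enantiomer is equally accessible, no carbon is discarded, and Cα is formed in the favourable sense.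

Alternative 2: C2–C3 and C4–C5 are cut at once, so the ring comes from a C–O–C three-atom unit and two alkene carbons.
- Forward key step: the parent carbonyl ylide, released from A7 by fluoride-induced 1,3-elimination, adds across the E-alkene of the acyl sultam A8 and gives A6.
- For: the ring is made in one step, and suprafacial addition to an E-alkene guarantees the trans relation. This is a firmer guarantee than the directed hydrogenation of the chosen route, and the approach is more convergent.
- Against: a very reactive, unstabilised ylide must distinguish the faces of an alkene flanked by two different carbonyl groups, which makes the reactive conformation and so the auxiliary control uncertain.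
- Against: after the key step the two carbonyl-bearing substituents need opposite fates. The sultam carbonyl must become CH2–aryl through cleavage, aryl addition and benzylic deoxygenation, while the aroyl group must stop at the (R)-alcohol and survive that deoxygenation. Both ring centres are α to carbonyl groups meanwhile, and the ketone reduction meets the same Felkin mismatch as in alternative 1.
- Comparison: this route is shorter up to the ring and longer and more delicate after it. The chosen route carries the benzyl carbon at the right oxidation level from the start and needs a single redox adjustment at Cα.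

Alternative 3: C2–C3 is cut, with the O1–C2 unit carried as an oxygen-bound CH2 radical and C4 and Cα set beforehand in an open chain.
- Forward key step: a tin hydride with a radical initiator removes the phenylseleno group of A10, the alkoxymethyl radical closes 5-exo-trig onto the styrene, and the benzylic radical is reduced to A9.
- For: A9 is the fully protected target, so only deprotection remains. The conditions are neutral, and Cα can be set before cyclisation by reliable auxiliary-based aldol chemistry, which is stronger Cα control than the chosen route offers.
- Against: C3 is set by 1,2-induction in a chair-like radical transition state. It predicts trans but is usually only moderate, and any cis isomer would have to be removed at the last stage.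
- Against: tin and selenium are used stoichiometrically, and A10 needs a multi-step asymmetric assembly of two adjacent stereocentres, an E-styrene and the selenomethyl ether. The benzyl ethers would also have to be removed by hydrogenolysis next to a para-hydroxybenzylic alcohol.
- Comparison: this route is equal or better at Cα and in the endgame and weaker at C3. The chosen route creates its first stereocentre catalytically in the ring-forming step and sets C3 by hydroxyl-directed hydrogen delivery.

Key step: step 7

Assumption: the absolute sense of induction of the cobalt–salen catalyst for this substrate is not derived here. The (R,R)-catalyst is written, and if the first run shows that it gives the mirror-image product, the (S,S)-catalyst is used with no other change.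

## Route

Step 1
Reactants: 1 oxetan-3-one; 2 triethyl phosphonoacetate
Product: 3 ethyl 2-(oxetan-3-ylidene)acetate
Conditions: NaH, THF, 0 °C; then 1, 0 °C → rt
Reagents that add atoms: none
Why: Horner–Wadsworth–Emmons olefination of a strained, unhindered ketone; the ring is symmetric, so no alkene geometry arises.

Step 2
Reactants: 3 ethyl 2-(oxetan-3-ylidene)acetate
Product: 4 ethyl 2-(oxetan-3-yl)acetate
Conditions: H2 (1 atm), Pd/C, EtOAc, rt
Reagents that add atoms: none
Why: Catalytic hydrogenation of an electron-poor trisubstituted alkene; the oxetane is inert under neutral conditions.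

Step 3
Reactants: 5 vanillin
Product: 6 3-methoxy-4-(triisopropylsilyloxy)benzaldehyde
Conditions: iPr3SiCl, imidazole, DMF, rt
Reagents that add atoms: chlorotri(propan-2-yl)silane, CC(C)[Si](Cl)(C(C)C)C(C)C
Why: Standard silylation of a phenol; the TIPS ether tolerates amide bases, amidine bases, hydride and Grignard reagents and is removed at the end by fluoride.

Step 4
Reactants: 4 ethyl 2-(oxetan-3-yl)acetate; 6 3-methoxy-4-(triisopropylsilyloxy)benzaldehyde
Product: 7 ethyl 3-hydroxy-3-[3-methoxy-4-(triisopropylsilyloxy)phenyl]-2-(oxetan-3-yl)propanoate (racemic, both diastereomers)
Conditions: LiN(iPr)2, THF, −78 °C; then 6, −78 °C; then AcOH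
Reagents that add atoms: none
Why: Aldol addition of a lithium ester enolate to a non-enolisable aryl aldehyde; the enolate carbon has no β-leaving group and the oxetane is not opened at low temperature, and both new stereocentres are removed in step 5.

Step 5
Reactants: 7 ethyl 3-hydroxy-3-[3-methoxy-4-(triisopropylsilyloxy)phenyl]-2-(oxetan-3-yl)propanoate
Product: 9 ethyl (E)-3-[3-methoxy-4-(triisopropylsilyloxy)phenyl]-2-(oxetan-3-yl)prop-2-enoate, via acetate 8 (not isolated)
Conditions: Ac2O, Et3N, DMAP (cat.), CH2Cl2, 0 °C → rt; then DBU, rt → 40 °C
Reagents that add atoms: acetic anhydride, CC(=O)OC(C)=O (its acetyl group is held only in intermediate 8; no atoms remain in 9)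
Why: Acetylation followed by E1cB elimination through the ester enolate, which should favour the more stable (E)-α-substituted cinnamate with the aryl group trans to the ester; the geometry is erased again in step 8, so it matters only for obtaining a single substrate for step 7.

Step 6
Reactants: 9 ethyl (E)-3-[3-methoxy-4-(triisopropylsilyloxy)phenyl]-2-(oxetan-3-yl)prop-2-enoate
Product: 10 (E)-3-[3-methoxy-4-(triisopropylsilyloxy)phenyl]-2-(oxetan-3-yl)prop-2-en-1-ol
Conditions: iBu2AlH, CH2Cl2, −78 °C; then aq. potassium sodium tartrate
Reagents that add atoms: none
Why: 1,2-Reduction of an α,β-unsaturated ester to the allylic alcohol; the cold quench and non-acidic work-up are meant to prevent an early, racemic closure of the oxetane by the aluminium alkoxide or by acid.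

Step 7
Reactants: 10 (E)-3-[3-methoxy-4-(triisopropylsilyloxy)phenyl]-2-(oxetan-3-yl)prop-2-en-1-ol
Product: 11 [(3S,4E)-4-{[3-methoxy-4-(triisopropylsilyloxy)phenyl]methylidene}oxolan-3-yl]methanol
Conditions: (R,R)-(salen)Co(OTf) (2–5 mol %; salen = N,N′-bis(3,5-di-tert-butylsalicylidene)cyclohexane-1,2-diamine dianion, cobalt trivalent), 4 Å molecular sieves, MeCN, 23 °C
Reagents that add atoms: none
Why: This is an enantioselective intramolecular oxetane opening of the type known for cobalt–salen-catalysed cyclisation of 3-substituted oxetanes with a pendant alcohol to 3-(hydroxymethyl)tetrahydrofurans. The Lewis-acidic trivalent cobalt centre binds the oxetane oxygen, and the allylic hydroxyl attacks one ring CH2 from the backside in an SN2 step, so the O1–C5 bond forms and the tetrahydrofuran closes in the 5-exo-tet mode with release of the four-ring strain. The former oxetane C3 becomes C4, and its configuration depends only on which of the two enantiotopic CH2 groups is attacked; since 10 is achiral, the chiral salen ligand is the sole control element. No regiochemical choice exists, because both CH2 groups give the same five-membered ring. The step needs enantiotopic-group selection (ligand), preference for oxetane activation over ionisation of the electron-rich cinnamyl-type alcohol (a mild oxophilic cobalt triflate in a non-acidic medium) and intra- over intermolecular opening (short tether, moderate dilution). The E-alkene is a spectator that keeps C3 planar, so only one stereocentre is formed, and a five-membered ring with an exocyclic alkene at the sp2 tether carbon is unstrained. The CH2OH group that is released is the future Cα and the directing group of step 8.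

Step 8
Reactants: 11 [(3S,4E)-4-{[3-methoxy-4-(triisopropylsilyloxy)phenyl]methylidene}oxolan-3-yl]methanol
Product: 12 [(3S,4R)-4-{[3-methoxy-4-(triisopropylsilyloxy)phenyl]methyl}oxolan-3-yl]methanol
Conditions: [Ir(cod)(PCy3)(py)]PF6 (2–5 mol %), H2 (1 atm), CH2Cl2, 0 °C → rt
Reagents that add atoms: none
Why: Hydroxyl-directed hydrogenation of a homoallylic alcohol; iridium bound to the CH2OH oxygen should deliver both hydrogens to the alkene face on which that group sits, so the new C3–H is cis to CH2OH and the benzyl group trans, which sets C3 (R). Any cis isomer is removed here, because after step 9 it could epimerise at C4 into the enantiomeric trans series.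

Step 9
Reactants: 12 [(3S,4R)-4-{[3-methoxy-4-(triisopropylsilyloxy)phenyl]methyl}oxolan-3-yl]methanol
Product: 13 (3R,4R)-4-{[3-methoxy-4-(triisopropylsilyloxy)phenyl]methyl}oxolane-3-carbaldehyde
Conditions: Dess–Martin periodinane, NaHCO3, CH2Cl2, 0 °C → rt
Reagents that add atoms: none
Why: Buffered Dess–Martin oxidation of a primary alcohol; C4 is now α to the carbonyl group but already has the more stable trans arrangement, and the aldehyde is used without storage.

Step 10
Reactants: 14 4-bromo-2-methoxyphenol
Product: 15 (4-bromo-2-methoxyphenoxy)triisopropylsilane
Conditions: iPr3SiCl, imidazole, DMF, rt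
Reagents that add atoms: chlorotri(propan-2-yl)silane, CC(C)[Si](Cl)(C(C)C)C(C)C
Why: Standard silylation of a phenol, giving the precursor of the ring B nucleophile with the same protecting group as ring A.

Step 11
Reactants: 15 (4-bromo-2-methoxyphenoxy)triisopropylsilane; 13 (3R,4R)-4-{[3-methoxy-4-(triisopropylsilyloxy)phenyl]methyl}oxolane-3-carbaldehyde
Product: 17 (R)-[3-methoxy-4-(triisopropylsilyloxy)phenyl][(3R,4R)-4-{[3-methoxy-4-(triisopropylsilyloxy)phenyl]methyl}oxolan-3-yl]methanol, via arylmagnesium bromide 16 (not isolated)
Conditions: 15, Mg, THF, 50 °C; then 13, THF, −78 → −20 °C; then H2O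
Reagents that add atoms: magnesium, [Mg] (held only in intermediate 16; no atoms remain in 17)
Why: Grignard addition to an α-branched aldehyde under Felkin–Anh control: with the larger C3 anti to the incoming aryl group and C5 next to the carbonyl oxygen, attack past the C4–H should give the (R)-carbinol. A magnesium chelate between the carbonyl oxygen and O1 exposes the same face, so both models agree; the minor epimer is removed by chromatography.

Step 12
Reactants: 17 (R)-[3-methoxy-4-(triisopropylsilyloxy)phenyl][(3R,4R)-4-{[3-methoxy-4-(triisopropylsilyloxy)phenyl]methyl}oxolan-3-yl]methanol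
Product: 18 4-[(R)-hydroxy{(3R,4R)-4-[(4-hydroxy-3-methoxyphenyl)methyl]oxolan-3-yl}methyl]-2-methoxyphenol (target)
Conditions: Bu4NF, AcOH, THF, 0 °C → rt
Reagents that add atoms: none
Why: Fluoride cleavage of two aryl silyl ethers; buffering with acetic acid avoids free phenoxide next to the benzylic alcohol, and no reductive or strongly acidic step touches the benzylic C–OH bond.

## Compound list

1 | oxetan-3-one | O=C1COC1 | starting material
2 | triethyl phosphonoacetate | CCOC(=O)CP(=O)(OCC)OCC | starting material
3 | ethyl 2-(oxetan-3-ylidene)acetate | CCOC(=O)C=C1COC1 | intermediate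
4 | ethyl 2-(oxetan-3-yl)acetate | CCOC(=O)CC1COC1 | intermediate
5 | vanillin | COc1cc(C=O)ccc1O | starting material
6 | 3-methoxy-4-(triisopropylsilyloxy)benzaldehyde | COc1cc(C=O)ccc1O[Si](C(C)C)(C(C)C)C(C)C | intermediate
7 | ethyl 3-hydroxy-3-[3-methoxy-4-(triisopropylsilyloxy)phenyl]-2-(oxetan-3-yl)propanoate (racemic, both diastereomers) | CCOC(=O)C(C1COC1)C(O)c1ccc(O[Si](C(C)C)(C(C)C)C(C)C)c(OC)c1 | intermediate
8 | ethyl 3-acetoxy-3-[3-methoxy-4-(triisopropylsilyloxy)phenyl]-2-(oxetan-3-yl)propanoate (not isolated) | CCOC(=O)C(C1COC1)C(OC(C)=O)c1ccc(O[Si](C(C)C)(C(C)C)C(C)C)c(OC)c1 | intermediate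
9 | ethyl (E)-3-[3-methoxy-4-(triisopropylsilyloxy)phenyl]-2-(oxetan-3-yl)prop-2-enoate | CCOC(=O)/C(C1COC1)=C/c1ccc(O[Si](C(C)C)(C(C)C)C(C)C)c(OC)c1 | intermediate
10 | (E)-3-[3-methoxy-4-(triisopropylsilyloxy)phenyl]-2-(oxetan-3-yl)prop-2-en-1-ol | OC/C(C1COC1)=C/c1ccc(O[Si](C(C)C)(C(C)C)C(C)C)c(OC)c1 | intermediate
11 | [(3S,4E)-4-{[3-methoxy-4-(triisopropylsilyloxy)phenyl]methylidene}oxolan-3-yl]methanol | OC[C@H]1COC/C1=C/c1ccc(O[Si](C(C)C)(C(C)C)C(C)C)c(OC)c1 | intermediate
12 | [(3S,4R)-4-{[3-methoxy-4-(triisopropylsilyloxy)phenyl]methyl}oxolan-3-yl]methanol | COc1cc(C[C@H]2COC[C@@H]2CO)ccc1O[Si](C(C)C)(C(C)C)C(C)C | intermediate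
13 | (3R,4R)-4-{[3-methoxy-4-(triisopropylsilyloxy)phenyl]methyl}oxolane-3-carbaldehyde | COc1cc(C[C@H]2COC[C@@H]2C=O)ccc1O[Si](C(C)C)(C(C)C)C(C)C | intermediate
14 | 4-bromo-2-methoxyphenol | COc1cc(Br)ccc1O | starting material
15 | (4-bromo-2-methoxyphenoxy)triisopropylsilane | COc1cc(Br)ccc1O[Si](C(C)C)(C(C)C)C(C)C | intermediate
16 | [3-methoxy-4-(triisopropylsilyloxy)phenyl]magnesium bromide (not isolated) | COc1cc([Mg]Br)ccc1O[Si](C(C)C)(C(C)C)C(C)C | intermediate
17 | (R)-[3-methoxy-4-(triisopropylsilyloxy)phenyl][(3R,4R)-4-{[3-methoxy-4-(triisopropylsilyloxy)phenyl]methyl}oxolan-3-yl]methanol | COc1cc(C[C@H]2COC[C@@H]2[C@@H](O)c2ccc(O[Si](C(C)C)(C(C)C)C(C)C)c(OC)c2)ccc1O[Si](C(C)C)(C(C)C)C(C)C | intermediate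
18 | 4-[(R)-hydroxy{(3R,4R)-4-[(4-hydroxy-3-methoxyphenyl)methyl]oxolan-3-yl}methyl]-2-methoxyphenol | COc1cc(C[C@H]2COC[C@@H]2[C@@H](O)c2ccc(O)c(OC)c2)ccc1O | target

## Step count and risks

Total step count: 12. Longest linear sequence: 10 steps (steps 1, 2, 4, 5, 6, 7, 8, 9, 11, 12, from oxetan-3-one 1 to 18).

Least certain steps:

**Step 7 (key step).**
- Most likely to go wrong is the discrimination between the two enantiotopic CH2 groups. The oxetane carries an alkenyl substituent and the nucleophile is an allylic hydroxyl on an sp2 tether, which differs from the saturated tethers on which this catalysis is best established.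
- Two further dangers are ionisation of the electron-rich allylic alcohol at the Lewis acid and a racemic background closure by traces of acid.
- Fallback, from 10 back to 11:
  - The ring is closed without chirality control using catalytic Sc(OTf)3 in CH2Cl2 at 0 °C, giving the racemic alcohol F1.
  - F1 is resolved by esterification with (S)-2-methoxy-2-phenylacetic acid (DCC, DMAP). This gives the (S)-2-methoxy-2-phenylacetate of 11, F2, and the (S)-2-methoxy-2-phenylacetate of the enantiomer of 11, F3, which are separated by chromatography or crystallisation.
  - F2 is cleaved with iBu2AlH at −78 °C and returns 11.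

**Step 8.**
- Hydroxyl direction may be incomplete, because the primary hydroxyl sits on a freely rotating arm and the ring oxygen competes for iridium. Hydrogen would then also add from the opposite face.
- The alkene may also migrate into the ring before it is reduced, which would destroy C4.
- Fallback, from 11 to 12:
  - Face selection is handed from the substrate to the catalyst. Compound 11 is hydrogenated with a chiral iridium phosphine–oxazoline complex of the [Ir(cod)(PHOX)]BArF type (BArF = tetrakis[3,5-bis(trifluoromethyl)phenyl]borate), a class that reduces trisubstituted aryl alkenes and cinnamyl-type alcohols under ligand control.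
  - The ligand antipode that reinforces the hydroxyl direction is used.
  - No new compound is made.

**Step 11.**
- The facial selectivity of the aryl addition may be only modest, because 1,2-induction from C4 rests on the size difference between C3 and C5.
- The basic reagent may also enolise the aldehyde, with partial epimerisation at C4.
- Fallback, from 17 as obtained in a mixture with its (S)-carbinol epimer F4, back to 17:
  - The mixture is oxidised with Dess–Martin periodinane to the aryl ketone F5.
  - F5 is reduced with (S)-2-methyl-CBS-oxazaborolidine and BH3·SMe2, which should give the (R)-carbinol 17 with the aryl group acting as the large substituent.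
  - This reduction runs against the Felkin preference of the ketone, so it depends on the reagent overriding the substrate.

**Step 5.**
- The elimination may give incomplete geometric control, since the branched oxetanyl group is cis to the aryl group in the E-isomer. Retro-aldol cleavage may also occur before the acetate is fully formed.
- The geometry has no influence on the final configuration, but a mixture would complicate step 7.
- Fallback, from 6 to 9:
  - One-pot bromination and Wittig olefination of 6 with Ph3P=CHCO2Et and N-bromosuccinimide gives ethyl (Z)-2-bromo-3-[3-methoxy-4-(triisopropylsilyloxy)phenyl]prop-2-enoate F6.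
  - F6 is coupled with retention of geometry with oxetan-3-ylzinc iodide F7, prepared from 3-iodooxetane and Zn, under Pd(OAc)2/CPhos catalysis (Negishi coupling). This gives 9 with the aryl group cis to the oxetane.

## Further compounds

F1 | step 7 | racemic [(4E)-4-{[3-methoxy-4-(triisopropylsilyloxy)phenyl]methylidene}oxolan-3-yl]methanol | OCC1COC/C1=C/c1ccc(O[Si](C(C)C)(C(C)C)C(C)C)c(OC)c1
F2 | step 7 | (S)-2-methoxy-2-phenylacetate of 11 | CO[C@H](C(=O)OC[C@H]1COC/C1=C/c1ccc(O[Si](C(C)C)(C(C)C)C(C)C)c(OC)c1)c1ccccc1
F3 | step 7 | (S)-2-methoxy-2-phenylacetate of the enantiomer of 11 | CO[C@H](C(=O)OC[C@@H]1COC/C1=C/c1ccc(O[Si](C(C)C)(C(C)C)C(C)C)c(OC)c1)c1ccccc1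
F0 | step 8 | none | none
F4 | step 11 | (S)-[3-methoxy-4-(triisopropylsilyloxy)phenyl][(3R,4R)-4-{[3-methoxy-4-(triisopropylsilyloxy)phenyl]methyl}oxolan-3-yl]methanol | COc1cc(C[C@H]2COC[C@@H]2[C@H](O)c2ccc(O[Si](C(C)C)(C(C)C)C(C)C)c(OC)c2)ccc1O[Si](C(C)C)(C(C)C)C(C)C
F5 | step 11 | [3-methoxy-4-(triisopropylsilyloxy)phenyl][(3R,4R)-4-{[3-methoxy-4-(triisopropylsilyloxy)phenyl]methyl}oxolan-3-yl]methanone | COc1cc(C[C@H]2COC[C@@H]2C(=O)c2ccc(O[Si](C(C)C)(C(C)C)C(C)C)c(OC)c2)ccc1O[Si](C(C)C)(C(C)C)C(C)C
F6 | step 5 | ethyl (Z)-2-bromo-3-[3-methoxy-4-(triisopropylsilyloxy)phenyl]prop-2-enoate | CCOC(=O)/C(Br)=C/c1ccc(O[Si](C(C)C)(C(C)C)C(C)C)c(OC)c1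
F7 | step 5 | oxetan-3-ylzinc iodide | I[Zn]C1COC1
A1 | alternative 1 | 2-[2-(4-benzyloxy-3-methoxyphenyl)-1,3-dithian-2-yl]-3-(4-benzyloxy-3-methoxybenzyl)-6,8-dioxabicyclo[3.2.1]octan-4-one, (1R,5S) bridgeheads | C1[C@H]2[C@H](C3(c4ccc(OCc5ccccc5)c(OC)c4)SCCCS3)[C@@H](Cc3ccc(OCc4ccccc4)c(OC)c3)C(=O)[C@@H](O1)O2
A2 | alternative 1 | (1R,5S)-6,8-dioxabicyclo[3.2.1]oct-2-en-4-one | C1[C@H]2C=CC(=O)[C@@H](O1)O2
A3 | alternative 1 | (1S,5R)-6,8-dioxabicyclo[3.2.1]oct-2-en-4-one (levoglucosenone from cellulose) | C1[C@@H]2C=CC(=O)[C@H](O1)O2
A4 | alternative 1 | 2-(4-benzyloxy-3-methoxyphenyl)-1,3-dithiane | COc1cc(C2SCCCS2)ccc1OCc1ccccc1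
A5 | alternative 1 | 4-benzyloxy-3-methoxybenzyl bromide | COc1cc(CBr)ccc1OCc1ccccc1
A6 | alternative 2 | trans-3-(4-benzyloxy-3-methoxybenzoyl)-4-(bornane-10,2-sultam-N-carbonyl)tetrahydrofuran | COc1cc(C(=O)[C@H]2COC[C@@H]2C(=O)N3S(=O)(=O)C[C@@]45CC[C@@H](C[C@H]34)C5(C)C)ccc1OCc1ccccc1
A7 | alternative 2 | chloromethyl (trimethylsilyl)methyl ether | C[Si](C)(C)COCCl
A8 | alternative 2 | N-[(E)-4-(4-benzyloxy-3-methoxyphenyl)-4-oxobut-2-enoyl]bornane-10,2-sultam | COc1cc(C(=O)/C=C/C(=O)N2S(=O)(=O)C[C@@]34CC[C@@H](C[C@H]23)C4(C)C)ccc1OCc1ccccc1
A9 | alternative 3 | target with both phenols as benzyl ethers and the carbinol as its tert-butyldimethylsilyl ether | COc1cc(C[C@H]2COC[C@@H]2[C@@H](O[Si](C)(C)C(C)(C)C)c2ccc(OCc3ccccc3)c(OC)c2)ccc1OCc1ccccc1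
A10 | alternative 3 | phenylselenomethyl ether of the open-chain (E)-styrene precursor | COc1cc(/C=C/[C@H](COC[Se]c2ccccc2)[C@@H](O[Si](C)(C)C(C)(C)C)c2ccc(OCc3ccccc3)c(OC)c2)ccc1OCc1ccccc1
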